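**Plan**

Numbering: flavanone numbering; unit 1 carries the 4-methoxyphenyl group, unit 2 the 4-hydroxyphenyl group; C3(1) means C3 of unit 1.
Retrosynthesis: after the benzyl ethers, the aryl ether bond O1(2)–C8a(2) is cut (fluoride displacement). The chain C4(1)–C3(1)–C3(2)–C4(2), a 1,4-diketone shared by the two pyranone rings, is then read as an opened 2,5-diarylfuran. C2(2) is an oxygen-bearing carbon β to the C4(2) ketone, so C2(2)–C3(2) is cut as an aldol bond masked in an oxetane. The furan is cut at C3(1)–C3(2) into a flavanone enolate and an α-bromo ketone.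
Forward: the pyranone of unit 1 comes from (2S)-isosakuranetin. A furan is fused onto it (steps 4–5), an oxetane is photo-fused onto the furan (step 7), water unravels both oxygen rings (step 8), and the pyranone of unit 2 is closed last (step 9).
Stereochemistry: C2(1) comes from the chiral pool. C2(2) and C3(2) come from the exo-selective cycloaddition on the furan face opposite the 4-methoxyphenyl group. C3(1) comes from kinetic protonation of the enol opposite the same group (2,3-cis).

Key step: step 7

Remark 1: read from the SMILES, the target is (2S,3S) in unit 1 (2,3-cis) and (2R,3S) in unit 2 (2,3-trans); the route is planned for this isomer.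
Remark 2: commercial (2S)-isosakuranetin is assumed to be enantiomerically pure; the 5-OH is left free until the C4 ketone has been converted into the furan, because benzylating it on the flavanone would need base strong enough to open the pyranone and racemise C2.

Step 1
Reactants: 1 (2S)-isosakuranetin
Product: 2 (2S)-7-(benzyloxy)-5-hydroxy-2-(4-methoxyphenyl)chroman-4-one
Conditions: BnOH, PPh3, DIAD, THF, 0 °C → rt
Reagents that add atoms: benzyl alcohol, OCc1ccccc1
Why: Mitsunobu etherification activates only the acidic, non-chelated 7-OH, leaves the hydrogen-bonded 5-OH untouched, and its neutral medium spares the base-labile C2 stereocentre.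

Step 2
Reactants: 3 2',4',6'-trifluoroacetophenone
Product: 5 1-[2,4-bis(benzyloxy)-6-fluorophenyl]ethanone, via 1-[4-(benzyloxy)-2,6-difluorophenyl]ethanone 4 (not isolated)
Conditions: BnOH (2.05 equiv), NaH (2.1 equiv), DMF, 0 °C → rt
Reagents that add atoms: benzyl alcohol, OCc1ccccc1
Why: Twofold nucleophilic aromatic substitution, in which the acetyl group activates the para fluoride (expected to go first in the dipolar solvent) and then one ortho fluoride, while each alkoxy group introduced deactivates the ring enough for the third fluoride to survive two equivalents of alkoxide.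

Step 3
Reactants: 5 1-[2,4-bis(benzyloxy)-6-fluorophenyl]ethanone
Product: 7 1-[2,4-bis(benzyloxy)-6-fluorophenyl]-2-bromoethanone, via trimethylsilyl enol ether 6 (not isolated)
Conditions: LiN(SiMe3)2, THF, −78 °C; Me3SiCl; then NBS, −78 → 0 °C
Reagents that add atoms: N-bromosuccinimide, O=C1CCC(=O)N1Br; chlorotrimethylsilane, C[Si](C)(C)Cl (silyl group of 6 only)
Why: Bromination of a preformed silyl enol ether with NBS confines the halogen to the α-carbon and spares the electron-rich dialkoxyarene that free bromine would attack.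

Step 4
Reactants: 2 (2S)-7-(benzyloxy)-5-hydroxy-2-(4-methoxyphenyl)chroman-4-one; 7 1-[2,4-bis(benzyloxy)-6-fluorophenyl]-2-bromoethanone
Product: 9 (2S,3R)-7-(benzyloxy)-3-{2-[2,4-bis(benzyloxy)-6-fluorophenyl]-2-oxoethyl}-5-hydroxy-2-(4-methoxyphenyl)chroman-4-one, via dilithium dianion 8 (not isolated)
Conditions: LiN(SiMe3)2 (2.3 equiv), THF, −78 → −40 °C; then 7, −78 °C; AcOH
Reagents that add atoms: none
Why: SN2 C-alkylation of a phenoxide–enolate dianion by an α-bromo ketone, in which the lithium phenoxide at C5 disfavours E1cB opening of the pyranone at low temperature and the enolate carbon is the most nucleophilic site; the new C3 centre (expected trans to the aryl group) is erased in step 5.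

Step 5
Reactants: 9 (2S,3R)-7-(benzyloxy)-3-{2-[2,4-bis(benzyloxy)-6-fluorophenyl]-2-oxoethyl}-5-hydroxy-2-(4-methoxyphenyl)chroman-4-one
Product: 10 (4R)-7-(benzyloxy)-2-[2,4-bis(benzyloxy)-6-fluorophenyl]-4-(4-methoxyphenyl)-4H-furo[3,2-c]chromen-9-ol
Conditions: TsOH·H2O (10 mol %), 4 Å MS, PhMe, 60 °C
Reagents that add atoms: none
Why: Paal–Knorr cyclodehydration of the 1,4-diketone gives the 2,5-diarylfuran and planarises C3(1); C2(1) becomes C4 of the furochromene untouched in space (S becomes R only through the priority rules), and acid strength and temperature are kept low because this centre now sits on a para-methoxybenzylic C–O bond.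

Step 6
Reactants: 10 (4R)-7-(benzyloxy)-2-[2,4-bis(benzyloxy)-6-fluorophenyl]-4-(4-methoxyphenyl)-4H-furo[3,2-c]chromen-9-ol
Product: 11 (4R)-7,9-bis(benzyloxy)-2-[2,4-bis(benzyloxy)-6-fluorophenyl]-4-(4-methoxyphenyl)-4H-furo[3,2-c]chromene
Conditions: BnBr, K2CO3, DMF, rt
Reagents that add atoms: benzyl bromide, BrCc1ccccc1
Why: Williamson etherification of a phenol that is no longer chelated or flanked by a ketone, so mild carbonate base is safe for the pyran ring, and it removes the phenolic O–H that would quench the triplet aldehyde by hydrogen transfer.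

Step 7
Reactants: 11 (4R)-7,9-bis(benzyloxy)-2-[2,4-bis(benzyloxy)-6-fluorophenyl]-4-(4-methoxyphenyl)-4H-furo[3,2-c]chromene; 12 4-(benzyloxy)benzaldehyde
Product: 13 exo-aryl oxetane photoadduct: the C2=C3 bond of the furan of 11 carries a cis-fused oxetane on the face opposite the 4-methoxyphenyl group, with the oxetane oxygen on the former C2 (now a ketal carbon, R, still bearing the fluoroaryl group) and the CH[4-(benzyloxy)phenyl] carbon (R, aryl exo) on the former C3 (S); chromene C4 unchanged (R)
Conditions: hν (365 nm), 12 (5 equiv), degassed C6H6, 10 °C; chromatography on Et3N-deactivated SiO2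
Reagents that add atoms: none
Why: The n,π* triplet of the aldehyde adds through oxygen to the aryl-bearing α-carbon of the furan, giving a triplet 1,4-biradical whose carbon radical is allylic and, through the ring-fused enol ether, benzylic; after spin inversion it closes the C2(2)–C3(2) bond at the unsubstituted β-carbon, which is the Paternò–Büchi reaction of aromatic aldehydes with furans, known as a threo-selective photochemical aldol equivalent. The only ring formed is the oxetane, closed by recombination of the two radical centres of the biradical into a four-membered ring fused cis to the dihydrofuran. The ketal carbon C4(2) follows from the cis fusion, C3(2) from attack on the furan face opposite the pseudo-axial 4-methoxyphenyl group at the neighbouring C4, and C2(2) from the exo placement of the aryl group that furan adducts show through the geometry of spin inversion. The step needs site selectivity for the unfused double bond (the fused one is tetrasubstituted and buried), oxygen-to-α-carbon regiochemistry (secured by the delocalised biradical and the free β-position), and exo and facial selectivity, both substrate-controlled, with wrong-face biradicals expected to revert by C–O cleavage. The twisted 2,6-disubstituted aryl group limits conjugation on the reacting side, 365 nm light should be absorbed mainly by the excess aldehyde, and energy transfer to the arylfuran chromophore should lower the quantum efficiency without consuming material.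

Step 8
Reactants: 13 exo-aryl oxetane photoadduct
Product: 15 (2S,3S)-5,7-bis(benzyloxy)-3-{(1S,2R)-1-[2,4-bis(benzyloxy)-6-fluorobenzoyl]-2-[4-(benzyloxy)phenyl]-2-hydroxyethyl}-2-(4-methoxyphenyl)chroman-4-one, via ring-opened enol 14 (not isolated)
Conditions: 0.02 M HCl, THF–H2O (4:1), 0 °C
Reagents that add atoms: water, O
Why: Acid-catalysed ketal hydrolysis in which the strained 2-aryl-2-alkoxyoxetane should ionise before the conjugated enol ether is protonated and water capture should outrun proton loss to a furan, so that the hemiketal opens to the aryl ketone, the C2(2) carbinol and the C4(1) enol, which is protonated at C3(1) opposite the pseudo-axial 4-methoxyphenyl group to give the kinetic 2,3-cis (3S) arrangement without breaking any bond at C2(2) or C3(2).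

Step 9
Reactants: 15 (2S,3S)-5,7-bis(benzyloxy)-3-{(1S,2R)-1-[2,4-bis(benzyloxy)-6-fluorobenzoyl]-2-[4-(benzyloxy)phenyl]-2-hydroxyethyl}-2-(4-methoxyphenyl)chroman-4-one
Product: 16 (2S,3S)-5,7-bis(benzyloxy)-3-{(2R,3S)-5,7-bis(benzyloxy)-2-[4-(benzyloxy)phenyl]-4-oxochroman-3-yl}-2-(4-methoxyphenyl)chroman-4-one
Conditions: Cs2CO3 (1.2 equiv), DMF, 0 °C → rt
Reagents that add atoms: none
Why: Intramolecular nucleophilic aromatic substitution closes the six-membered ring as the benzylic alkoxide displaces the fluoride ortho to the ketone (both alkoxy groups are meta to the reacting carbon and do not deactivate it); the carbinol C–O bond is not broken, so C2(2) is retained and the anti aldol becomes the 2,3-trans flavanone, while a weak base at low temperature limits enolisation and retro-aldol cleavage.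

Step 10
Reactants: 16 (2S,3S)-5,7-bis(benzyloxy)-3-{(2R,3S)-5,7-bis(benzyloxy)-2-[4-(benzyloxy)phenyl]-4-oxochroman-3-yl}-2-(4-methoxyphenyl)chroman-4-one
Product: 17 (2S,3S)-5,7-dihydroxy-3-[(2R,3S)-5,7-dihydroxy-2-(4-hydroxyphenyl)-4-oxochroman-3-yl]-2-(4-methoxyphenyl)chroman-4-one (CNP0196568.4)
Conditions: H2 (1 atm), Pd/C, EtOAc–MeOH, rt
Reagents that add atoms: none
Why: Hydrogenolysis of the five benzyl ethers over palladium on carbon is neutral, so neither chromanone is enolised and the methyl ether is untouched; the reaction is stopped after uptake of five equivalents to avoid cleavage of the benzylic C2–O bonds.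

**Compound list**

1 | (2S)-isosakuranetin, (2S)-5,7-dihydroxy-2-(4-methoxyphenyl)chroman-4-one | COc1ccc([C@@H]2CC(=O)c3c(O)cc(O)cc3O2)cc1 | starting material
2 | (2S)-7-(benzyloxy)-5-hydroxy-2-(4-methoxyphenyl)chroman-4-one | COc1ccc([C@@H]2CC(=O)c3c(O)cc(OCc4ccccc4)cc3O2)cc1 | intermediate
3 | 2',4',6'-trifluoroacetophenone | CC(=O)c1c(F)cc(F)cc1F | starting material
4 | 1-[4-(benzyloxy)-2,6-difluorophenyl]ethanone | CC(=O)c1c(F)cc(OCc2ccccc2)cc1F | intermediate
5 | 1-[2,4-bis(benzyloxy)-6-fluorophenyl]ethanone | CC(=O)c1c(F)cc(OCc2ccccc2)cc1OCc1ccccc1 | intermediate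
6 | trimethylsilyl enol ether of 5, {1-[2,4-bis(benzyloxy)-6-fluorophenyl]ethenyloxy}trimethylsilane | C=C(O[Si](C)(C)C)c1c(F)cc(OCc2ccccc2)cc1OCc1ccccc1 | intermediate
7 | 1-[2,4-bis(benzyloxy)-6-fluorophenyl]-2-bromoethanone | O=C(CBr)c1c(F)cc(OCc2ccccc2)cc1OCc1ccccc1 | intermediate
8 | dilithium dianion of 2 (C5 phenoxide, C3=C4 enolate) | COc1ccc([C@H]2Oc3cc(OCc4ccccc4)cc([O-])c3C([O-])=C2)cc1.[Li+].[Li+] | intermediate
9 | (2S,3R)-7-(benzyloxy)-3-{2-[2,4-bis(benzyloxy)-6-fluorophenyl]-2-oxoethyl}-5-hydroxy-2-(4-methoxyphenyl)chroman-4-one | COc1ccc([C@H]2Oc3cc(OCc4ccccc4)cc(O)c3C(=O)[C@@H]2CC(=O)c2c(F)cc(OCc3ccccc3)cc2OCc2ccccc2)cc1 | intermediate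
10 | (4R)-7-(benzyloxy)-2-[2,4-bis(benzyloxy)-6-fluorophenyl]-4-(4-methoxyphenyl)-4H-furo[3,2-c]chromen-9-ol | COc1ccc([C@H]2Oc3cc(OCc4ccccc4)cc(O)c3-c3oc(-c4c(F)cc(OCc5ccccc5)cc4OCc4ccccc4)cc32)cc1 | intermediate
11 | (4R)-7,9-bis(benzyloxy)-2-[2,4-bis(benzyloxy)-6-fluorophenyl]-4-(4-methoxyphenyl)-4H-furo[3,2-c]chromene | COc1ccc([C@H]2Oc3cc(OCc4ccccc4)cc(OCc4ccccc4)c3-c3oc(-c4c(F)cc(OCc5ccccc5)cc4OCc4ccccc4)cc32)cc1 | intermediate
12 | 4-(benzyloxy)benzaldehyde | O=Cc1ccc(OCc2ccccc2)cc1 | starting material
13 | exo-aryl oxetane photoadduct of 11 and 12 (oxetane cis-fused to the dihydrofuran, opposite the 4-methoxyphenyl group; ketal carbon R, ring-fusion CH S, aryl-bearing CH R, chromene C4 R) | COc1ccc([C@H]2Oc3cc(OCc4ccccc4)cc(OCc4ccccc4)c3C3=C2[C@H]4[C@H](c5ccc(OCc6ccccc6)cc5)O[C@@]4(c4c(F)cc(OCc5ccccc5)cc4OCc4ccccc4)O3)cc1 | intermediate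
14 | ring-opened enol: (2R)-5,7-bis(benzyloxy)-2-(4-methoxyphenyl)-2H-chromen-4-ol carrying at C3 the (1S,2R)-1-aroyl-2-aryl-2-hydroxyethyl chain of 15 | COc1ccc([C@H]2Oc3cc(OCc4ccccc4)cc(OCc4ccccc4)c3C(O)=C2[C@H](C(=O)c2c(F)cc(OCc3ccccc3)cc2OCc2ccccc2)[C@@H](O)c2ccc(OCc3ccccc3)cc2)cc1 | intermediate
15 | (2S,3S)-5,7-bis(benzyloxy)-3-{(1S,2R)-1-[2,4-bis(benzyloxy)-6-fluorobenzoyl]-2-[4-(benzyloxy)phenyl]-2-hydroxyethyl}-2-(4-methoxyphenyl)chroman-4-one | COc1ccc([C@H]2Oc3cc(OCc4ccccc4)cc(OCc4ccccc4)c3C(=O)[C@H]2[C@H](C(=O)c2c(F)cc(OCc3ccccc3)cc2OCc2ccccc2)[C@@H](O)c2ccc(OCc3ccccc3)cc2)cc1 | intermediate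
16 | (2S,3S)-5,7-bis(benzyloxy)-3-{(2R,3S)-5,7-bis(benzyloxy)-2-[4-(benzyloxy)phenyl]-4-oxochroman-3-yl}-2-(4-methoxyphenyl)chroman-4-one | COc1ccc([C@H]2Oc3cc(OCc4ccccc4)cc(OCc4ccccc4)c3C(=O)[C@H]2[C@@H]2C(=O)c3c(OCc4ccccc4)cc(OCc4ccccc4)cc3O[C@H]2c2ccc(OCc3ccccc3)cc2)cc1 | intermediate
17 | (2S,3S)-5,7-dihydroxy-3-[(2R,3S)-5,7-dihydroxy-2-(4-hydroxyphenyl)-4-oxochroman-3-yl]-2-(4-methoxyphenyl)chroman-4-one | COc1ccc([C@H]2Oc3cc(O)cc(O)c3C(=O)[C@H]2[C@@H]2C(=O)c3c(O)cc(O)cc3O[C@H]2c2ccc(O)cc2)cc1 | target

**Step count and risks**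

Total: 10 steps. Longest linear sequence: 9 steps (from 3 through steps 2–10); the branch from 1 is 8 steps.

Step 7. The arylfuran chromophore may quench the aldehyde triplet by energy transfer, or the aldehyde may add to the furan face next to the 4-methoxyphenyl group.

Step 8. The ring-opened cation may lose a proton and re-aromatise to a 3-furylcarbinol, or C3(1) may be protonated on the wrong face while the bicycle is still intact. The fallback unmasks the enol ether oxidatively and removes the auxiliary atom by a radical; it sets out from 13 and comes back at 15. Iodohydration of the enol ether of 13 (N-iodosuccinimide, NaHCO3, THF–H2O, −20 °C) attacks C3(1). The hemiketal formed at C4(1) collapses, and the 2-hydroxyoxetane so revealed opens by strain release without any cation next to the C3(2)–H bond. This should give the 3-iodo derivative of 15, (2R)-5,7-bis(benzyloxy)-3-iodo-3-{(1S,2R)-1-[2,4-bis(benzyloxy)-6-fluorobenzoyl]-2-[4-(benzyloxy)phenyl]-2-hydroxyethyl}-2-(4-methoxyphenyl)chroman-4-one F1 (configuration at the iodinated carbon immaterial). Radical deiodination (Bu3SnH, Et3B/air, PhMe, −78 °C) passes through the planar α-keto radical, which should take hydrogen from the bulky stannane opposite the 4-methoxyphenyl group and give 15.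

Step 9. Under carbonate base the aldolate may undergo retro-aldol cleavage, C3(1) may epimerise to the more stable 2,3-trans arrangement, or the pyranone of unit 1 may open by E1cB. The fallback avoids any standing Brønsted base; it sets out from 15 and comes back at 16. Neutral silylation of 15 (N-(trimethylsilyl)imidazole, CH2Cl2, rt) gives the trimethylsilyl ether of the C2(2) carbinol, F2. Ring closure then follows by fluoride-catalysed desilylative substitution (catalytic CsF or tetrabutylammonium difluorotriphenylsilicate, DMF, rt). The alkoxide is released only transiently, the Si–F bond is the driving force, and each ring closure returns the fluoride that starts the next, giving 16.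

Further compounds
F1 | step 8 | 3-iodo derivative of 15 (iodine at C3 of unit 1, drawn opposite the 4-methoxyphenyl group) | COc1ccc([C@H]2Oc3cc(OCc4ccccc4)cc(OCc4ccccc4)c3C(=O)[C@@]2(I)[C@H](C(=O)c2c(F)cc(OCc3ccccc3)cc2OCc2ccccc2)[C@@H](O)c2ccc(OCc3ccccc3)cc2)cc1
F2 | step 9 | trimethylsilyl ether of 15 at the C2(2) carbinol | COc1ccc([C@H]2Oc3cc(OCc4ccccc4)cc(OCc4ccccc4)c3C(=O)[C@H]2[C@H](C(=O)c2c(F)cc(OCc3ccccc3)cc2OCc2ccccc2)[C@@H](O[Si](C)(C)C)c2ccc(OCc3ccccc3)cc2)cc1
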